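Watch the partner first, and read the substrate only against it.

| setting | ochre | teal | grey | violet |
|---|---|---|---|---|
| substrate | 0.40 M | 0.40 M | 0.40 M | 0.40 M (fed, over 2.00 min) |
| partner | 3.00 equiv | 3.00 equiv | 3.00 equiv | 3.00 equiv |
| remark | one stirred flow tank at steady state, fed with the mixture as stated, mean residence time 7.50 min | a single well-mixed tank run continuously and read at steady state, 2.5 min in it on average | a closed flask charged with all of it at once and left for 2.5 min | all but substrate at the start; substrate goes in evenly over 2.00 min, the run ends at 2.5 min |
| time |  |  | 2.5 min | 2.5 min |

    substrate + partner ⇌ intermediate (K1 = 3.0 /M, k1 = 0.010 /M/s)
    intermediate ⇌ target + released group (K2 = 1.2 M, k2 = 0.0073 /s)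
    target + released group → side product (k3 = 0.028 /M/s)
    partner → decomposed reagent (k4 = 0.0081 /s)
    released group → by-product carried off (k5 = 0.33 /s)

- the stated concentrations are those of everything mixed, before any reaction; amounts are the same in each set-up
- the feed brings no volume worth counting
- run time (grey): 2.5 min

- the set-up with the highest amount of intermediate at the outlet or at the end, in percent of the substrate put in ("none" if the first two lie within 2 percentage points) (ochre / teal / grey / violet / none)
- amount of intermediate at the outlet or at the end, in percent of the substrate put in, ochre
- amount of intermediate at the outlet or at the end, in percent of the substrate put in, teal
- amount of intermediate at the outlet or at the end, in percent of the substrate put in, grey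
- amount of intermediate at the outlet or at the end, in percent of the substrate put in, violet

**Minutes.** I opened with the tanks and argued that the released group could be set aside, since it is stripped at 0.33 /s, a constant far above the 0.0073 /s of the intermediate's onward step. That leaves the intermediate three exits: the outlet, the way back and the way onward. I therefore proposed the hold time, the mean time an intermediate stays before any exit, which is one over the sum of the three rate constants. For teal, with 2.5 min in the tank on average, it is 0.963 min. Set it against the making time, 1/(k1[partner]), a pseudo-first-order time, and the tank balance gives [intermediate]/[substrate] as hold time over making time.

A colleague objected that [partner] was unknown. So we went round. Counting decomposition first, of 1.20 M, teal keeps 0.542 M, the ratio is 0.313, and substrate left is 60.4%. Putting that substrate back charges the partner for what it made: 0.470 M, ratio 0.272, substrate 63.7%. Teal's intermediate is then 17.3%.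

For ochre I took one round, which ran high in teal: hold time 1.30 min, partner 0.258 M, intermediate 10.8%.

The colleague then took grey, which has no outlet, so its hold time is 1.57 min. She read the end as reflecting partner one hold time earlier, 0.763 M, with substrate left at 35.3%, giving 25.3%. Violet's substrate arrives 1.00 min late on average, so she scaled grey by 0.615, giving 15.6%. We committed to grey.

The forecast gave ochre 9.9%, teal 17.4%, grey 22.1% and violet 18.7%, and named grey, the pick we committed to, on the ground that “The closed flask wins because all the substrate meets the partner at full strength early on”; its value for grey is lower than the one reckoned at the meeting.

The simulation gives ochre 9.93%, teal 17.5%, grey 23.5% and violet 18.9%, so grey stands highest.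

In teal, with [partner] at 0.476 M, the making time is 3.50 min, longer than the hold time of 0.963 min, and their ratio is 0.275. In grey at 1.25 min, with partner at 45.0% of its charge, the making time is 3.09 min against a hold time of 1.57 min, a ratio of 0.508, and the reading of intermediate over substrate there is 0.501.

The constants used here are assumed; the flask was simulated.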